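The route opens ring B of the bicyclo[3.3.1]nonane at C1–C8 and removes the C7 side chain at C7–C1'. The feature used is the chain C5–C6H2–C7H(prenyl)–C8Me2–C1. It is a C5 prenyl group that has taken up a dimethylallyl cation at C7 and been captured at C8 by enol carbon C1. One enzymatic operation thus forms two C–C bonds, ring B and the stereocentres C1 and C7. The substrate is a monocyclic, dearomatised maclurin derivative, used as the single (S)-C5 enantiomer. In it C5 carries geranyl and prenyl, C1 prenyl, and C3 the 3,4-dihydroxybenzoyl group. The catechol is masked during every basic alkylation, and C5 is resolved before the enzyme.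

Key step: step 7

Numbering: C1 is the prenyl bridgehead, C2–C3(aroyl)–C4 the enolised 1,3-diketone, C5 the geranyl bridgehead, then C6H2, C7H(prenyl), C8Me2, and C9 the bridging ketone. The ring-A carbons of all monocyclic compounds keep these numbers.

Reading of the target: the configuration is (1S,5S,7S). The C7 prenyl group is endo, that is, cis to the C2–C3–C4 bridge on ring B. C5 of 11 has the same spatial arrangement as C5 of 13.

Assumption: each enolised β-triketone is drawn as one tautomer. The tautomers equilibrate and count as one compound, and CIP descriptors refer to the tautomer drawn.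

Design remark: the two C5 antipodes differ only in which arm, prenyl or geranyl, stands on a given ring face. The (R)-antipode would therefore offer its geranyl C2'=C3' bond to the cation and could give an isomer of the same mass. For this reason only (S)-11 is given to the enzyme.

Step 1
Reactants: 1 maclurin; 2 prenyl bromide
Product: 6 3,5-diprenylmaclurin, via maclurin borate 3 (not isolated), via monoprenylmaclurin borate 4 (not isolated), via diprenylmaclurin borate 5 (not isolated)
Conditions: Na2B4O7·10H2O, KOH (pH about 10), H2O, argon, 0 °C to rt; then cold 1 M HCl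
Reagents that add atoms: prenyl bromide 2, CC(C)=CCBr
Why: Aqueous-base C-alkylation of an acylphloroglucinol phenoxide should put one prenyl group on each of the two free ring-A carbons, while the catechol sits in its cyclic borate, a classical transient mask that blocks O-alkylation and autoxidation and hydrolyses on acidification; no stereocentre is formed.

Step 2
Reactants: 6 3,5-diprenylmaclurin
Product: 7 3',4'-bis-O-triisopropylsilyl-3,5-diprenylmaclurin
Conditions: i-Pr3SiCl, imidazole, DMF, 0 °C to rt
Reagents that add atoms: chlorotriisopropylsilane, CC(C)[Si](Cl)(C(C)C)C(C)C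
Why: Silyl ether formation with a bulky chlorosilane should be sterically selective, because every ring-A hydroxyl is flanked by two ortho substituents (and two lie next to the chelating ketone) whereas the catechol hydroxyls are open.

Step 3
Reactants: 7 3',4'-bis-O-triisopropylsilyl-3,5-diprenylmaclurin; 8 geranyl bromide
Product: 9 racemic bis-TIPS ether of the dearomatised 5-geranyl-1,5-diprenyl aroylphloroglucinol
Conditions: LiN(SiMe3)2 (3.3 equiv), THF, −78 to 0 °C; 8 (1.1 equiv); then AcOH
Reagents that add atoms: geranyl bromide 8, CC(C)=CCC/C(C)=C/CBr
Why: This is the alkylative dearomatisation known from lupulone-type syntheses: the tightly ion-paired lithium trisphenoxide should react through carbon with the soft allylic bromide by SN2 with the E alkene retained, the two prenyl-bearing carbons are homotopic so that one constitution results, and C5 forms as a racemate.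

Step 4
Reactants: 9 racemic bis-TIPS ether
Product: 10 (S)-enantiomer of 9
Conditions: preparative SFC, amylose tris(3,5-dimethylphenylcarbamate) phase, CO2/i-PrOH, 0.1% HCO2H
Reagents that add atoms: none
Why: Chromatographic resolution on a polysaccharide chiral phase fixes C5, which as an all-carbon quaternary centre cannot racemise later; the (S)-antipode is to be identified by comparing its electronic circular dichroism with the computed curve.

Step 5
Reactants: 10 (S)-bis-TIPS ether
Product: 11 (S)-5-geranyl-1,5-diprenyl-3-(3,4-dihydroxybenzoyl) dearomatised phloroglucinol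
Conditions: Et3N·3HF, THF, argon, 0 °C to rt
Reagents that add atoms: none
Why: Fluoride cleavage of aryl silyl ethers is driven by the Si–F bond, and the weakly acidic, non-basic reagent should leave the four alkenes, the enolised triketone, the free catechol and C5 untouched.

Step 6
Reactants: 2 prenyl bromide
Product: 12 dimethylallyl diphosphate (DMAPP, handled as its triammonium salt)
Conditions: (n-Bu4N)3HP2O7, MeCN, rt; cation-exchange resin (NH4+ form); cellulose chromatography
Reagents that add atoms: tris(tetra-n-butylammonium) hydrogen diphosphate, CCCC[N+](CCCC)(CCCC)CCCC.CCCC[N+](CCCC)(CCCC)CCCC.CCCC[N+](CCCC)(CCCC)CCCC.OP(=O)([O-])OP(=O)([O-])[O-]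
Why: SN2 displacement of a primary allylic halide by the diphosphate anion in a dipolar aprotic solvent is the standard preparation of allylic diphosphates, and ion exchange gives the water-soluble salt; no stereocentre is involved.

Step 7
Reactants: 11 (S)-dearomatised precursor; 12 DMAPP
Product: 13 target, (1S,5S,7S)-3-(3,4-dihydroxybenzoyl)-5-[(2E)-3,7-dimethylocta-2,6-dienyl]-4-hydroxy-8,8-dimethyl-1,7-bis(3-methylbut-2-enyl)bicyclo[3.3.1]non-3-ene-2,9-dione
Conditions: engineered UbiA-type prenyltransferase (yeast microsomes), 12 (3 equiv), MgCl2, HEPES pH 7.5, sodium ascorbate, 2% DMSO, argon, 30 °C; EtOAc extraction, reversed-phase HPLC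
Reagents that add atoms: dimethylallyl diphosphate 12, CC(C)=CCOP(=O)(O)OP(=O)(O)O
Why: Proposed new method: in the active site the diphosphate of 12 departs with the help of bound magnesium, the allyl cation bonds through C1' to C7 of the C5-prenyl double bond of 11 so that the charge lands on tertiary C8 (Markovnikov), and carbon C1 of the C9/C1 enolate captures C8 while the C9 oxygen becomes the bridging ketone. The closest known reaction type is the terminal prenylative bicyclisation by membrane-bound UbiA-family transferases in the biosynthesis of bridgehead-acyl polyprenylated acylphloroglucinols, and since none is known for a C3-aroyl, C5-geranyl substrate, homologues from Garcinia and Clusia transcriptomes would have to be screened and evolved. Ring B (C1, C8, C7, C6, C5, C9) closes as a six-membered cation–enolate cyclisation that is endo with respect to both the C7=C8 alkene and the C9=C1 enolate. C1 is set by the substrate, because the three-atom arm anchored at (S)-C5 can reach C1 only on the ring face on which it stands, so the resolved centre decides the sense of the bridge. C7 is set by the enzyme, which must hold the arm in a boat-shaped geometry and deliver the cation anti to the forming C1–C8 bond, so that the new prenyl group ends endo, beside C2–C3–C4. Among the four side-chain double bonds only that of the C5-prenyl arm may react, and C1 rather than C3 or an enol oxygen must terminate: the single enantiomer places prenyl and not geranyl on the reactive face, the hydrogen-bonded aroyl chelate lowers the nucleophilicity of C3, and the rest depends on the active site.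

Compound list
1 | maclurin, (3,4-dihydroxyphenyl)(2,4,6-trihydroxyphenyl)methanone | O=C(c1ccc(O)c(O)c1)c1c(O)cc(O)cc1O | starting material
2 | prenyl bromide, 1-bromo-3-methylbut-2-ene | CC(C)=CCBr | starting material
3 | maclurin 3',4'-cyclic borate, sodium salt | [Na+].O=C(c1ccc2O[B-](O)(O)Oc2c1)c1c(O)cc(O)cc1O | intermediate
4 | 3-prenylmaclurin 3',4'-cyclic borate, sodium salt | [Na+].CC(C)=CCc1c(O)cc(O)c(C(=O)c2ccc3O[B-](O)(O)Oc3c2)c1O | intermediate
5 | 3,5-diprenylmaclurin 3',4'-cyclic borate, sodium salt | [Na+].CC(C)=CCc1c(O)c(CC=C(C)C)c(O)c(C(=O)c2ccc3O[B-](O)(O)Oc3c2)c1O | intermediate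
6 | 3,5-diprenylmaclurin | CC(C)=CCc1c(O)c(CC=C(C)C)c(O)c(C(=O)c2ccc(O)c(O)c2)c1O | intermediate
7 | 3',4'-bis-O-triisopropylsilyl-3,5-diprenylmaclurin | CC(C)=CCc1c(O)c(CC=C(C)C)c(O)c(C(=O)c2ccc(O[Si](C(C)C)(C(C)C)C(C)C)c(O[Si](C(C)C)(C(C)C)C(C)C)c2)c1O | intermediate
8 | geranyl bromide, (2E)-1-bromo-3,7-dimethylocta-2,6-diene | CC(C)=CCC/C(C)=C/CBr | starting material
9 | racemic bis-TIPS ether of the dearomatised compound (C5 quaternary with geranyl and prenyl, C1 prenyl, C3 aroyl) | CC(C)=CCC/C(C)=C/CC1(CC=C(C)C)C(O)=C(CC=C(C)C)C(=O)C(C(=O)c2ccc(O[Si](C(C)C)(C(C)C)C(C)C)c(O[Si](C(C)C)(C(C)C)C(C)C)c2)=C1O | intermediate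
10 | (S)-enantiomer of 9 | CC(C)=CCC/C(C)=C/C[C@@]1(CC=C(C)C)C(O)=C(CC=C(C)C)C(=O)C(C(=O)c2ccc(O[Si](C(C)C)(C(C)C)C(C)C)c(O[Si](C(C)C)(C(C)C)C(C)C)c2)=C1O | intermediate
11 | (S)-5-geranyl-1,5-diprenyl-3-(3,4-dihydroxybenzoyl) dearomatised phloroglucinol, precursor of the key step | CC(C)=CCC/C(C)=C/C[C@@]1(CC=C(C)C)C(O)=C(CC=C(C)C)C(=O)C(C(=O)c2ccc(O)c(O)c2)=C1O | intermediate
12 | dimethylallyl diphosphate (acid form drawn, triammonium salt used) | CC(C)=CCOP(=O)(O)OP(=O)(O)O | intermediate
13 | target, (1S,5S,7S), C7 prenyl endo | CC(C)=CCC/C(C)=C/C[C@]12C[C@H](CC=C(C)C)C(C)(C)[C@](CC=C(C)C)(C(=O)C(C(=O)c3ccc(O)c(O)c3)=C1O)C2=O | target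

Total step count: 7. Longest linear sequence: 6 (steps 1, 2, 3, 4, 5 and 7).

Steps most likely to fail

1. Step 7 (new method). The transferase may not turn over the unnatural substrate. The cation may also be intercepted by another double bond, by C3, by an enol oxygen or by water.

The fallback uses known chemistry, sets out from 1 and returns at 13. The C7 stereocentre with its prenyl group is bought as (R)-lavandulol, and the C8 cation is made by protonation.
- The conditions of step 1 are used with one equivalent of 2 so that the reaction halts at 4. One equivalent of 8 is added to the same flask to give 3-geranyl-5-prenylmaclurin borate F1.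
- Acidification releases 3-geranyl-5-prenylmaclurin F2, which is silylated as in step 2 to its bis-TIPS ether F3.
- (R)-Lavandulol with Tf2O and 2,6-lutidine gives (R)-lavandulyl triflate F4.
- Alkylative dearomatisation of F3 with LiN(SiMe3)2 and F4 gives the 5-geranyl-5-lavandulyl-1-prenyl dienone F5. It must be separated by chromatography from its C5 epimer and from the isomers alkylated at the prenyl-bearing carbon.
- Formic acid at room temperature protonates the isopropenyl group in the Markovnikov sense. C1 then captures the C8 cation in the known biomimetic cation–enol cyclisation of dearomatised acylphloroglucinols, giving the bis-TIPS ether of the target F6.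
- Cyclised isomers that arise from protonation of the geranyl C2'=C3' bond are removed at this stage.
- Et3N·3HF as in step 5 then gives 13.

In this fallback C7 comes from the chiral pool, C5 from diastereomer separation and C1 from the tether.

2. Step 3. O-alkylation of the ring-A phenoxides may compete with C-alkylation, a second alkylation may occur at C1, and silyl groups may be lost under the basic conditions.

The fallback sets out from 7 and returns at 9.
- Geraniol with methyl chloroformate and pyridine gives geranyl methyl carbonate F7.
- F7 is ionised by Pd(PPh3)4 (zerovalent palladium) in THF at room temperature.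
- In this Tsuji–Trost allylic dearomatisation the liberated methoxide is the only base.
- Attack at the unhindered allyl terminus should give the linear geranyl product.
- O-allylated material re-ionises, so the C-alkylated dienone 9 should accumulate as the irreversible product.

3. Step 1. Masking may be incomplete, which leads to O-alkylation or autoxidation of the catechol. Over-prenylation with premature dearomatisation is also possible.

The fallback sets out from 1 and returns at 6.
- It is a Friedel–Crafts prenylation of unprotected maclurin with 2-methylbut-3-en-2-ol and BF3·OEt2 in dioxane at room temperature.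
- No phenoxide is present, so no oxygen is alkylated.
- The acyl-deactivated ring carrying the catechol should stay inert.
- The two free ring-A carbons are substituted by the prenyl cation equivalent, and chroman by-products are removed by chromatography.

Further compounds
F1 | step 7 | 3-geranyl-5-prenylmaclurin 3',4'-cyclic borate, sodium salt | [Na+].CC(C)=CCC/C(C)=C/Cc1c(O)c(CC=C(C)C)c(O)c(C(=O)c2ccc3O[B-](O)(O)Oc3c2)c1O
F2 | step 7 | 3-geranyl-5-prenylmaclurin | CC(C)=CCC/C(C)=C/Cc1c(O)c(CC=C(C)C)c(O)c(C(=O)c2ccc(O)c(O)c2)c1O
F3 | step 7 | 3',4'-bis-O-triisopropylsilyl ether of F2 | CC(C)=CCC/C(C)=C/Cc1c(O)c(CC=C(C)C)c(O)c(C(=O)c2ccc(O[Si](C(C)C)(C(C)C)C(C)C)c(O[Si](C(C)C)(C(C)C)C(C)C)c2)c1O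
F4 | step 7 | (R)-lavandulyl trifluoromethanesulfonate | O=S(=O)(OC[C@H](CC=C(C)C)C(C)=C)C(F)(F)F
F5 | step 7 | bis-TIPS 5-geranyl-5-[(S)-lavandulyl]-1-prenyl dearomatised aroylphloroglucinol, C5 as in 11 | CC(C)=CCC/C(C)=C/C[C@@]1(C[C@H](CC=C(C)C)C(C)=C)C(O)=C(CC=C(C)C)C(=O)C(C(=O)c2ccc(O[Si](C(C)C)(C(C)C)C(C)C)c(O[Si](C(C)C)(C(C)C)C(C)C)c2)=C1O
F6 | step 7 | 3',4'-bis-O-triisopropylsilyl ether of 13 | CC(C)=CCC/C(C)=C/C[C@]12C[C@H](CC=C(C)C)C(C)(C)[C@](CC=C(C)C)(C(=O)C(C(=O)c3ccc(O[Si](C(C)C)(C(C)C)C(C)C)c(O[Si](C(C)C)(C(C)C)C(C)C)c3)=C1O)C2=O
F7 | step 3 | geranyl methyl carbonate | CC(C)=CCC/C(C)=C/COC(=O)OC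
F0 | step 1 | none | none
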